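**Strategy.** Everything rests on cutting the 2,4-disubstituted furan at O1–C2 and C2–C3: O1, C5, C4 and C3 are the atoms of a protected propargyl alcohol, and C2 with its aryl ring is the carbonyl carbon of an aroyl chloride. One flask couples the two to an ynone, adds HI across the triple bond and closes the furan, so that the masked quinone ring sits at C2 and iodine at C4, a position that substitution of a preformed furan would not reach. The precursors are 2,5-dimethoxybenzoyl chloride, the tetrahydropyranyl ether of propargyl alcohol and NaI. The iodide then becomes the side-chain ketone, which is reduced to the (S)-carbinol, acylated and finally oxidised to the quinone.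

Key step: step 1

Remark: 2 is used as the racemate; its acetal carbon leaves with the protecting group in step 1 and has no influence on the product. The carbinol carbon of the target is (S) (O > furan C4 > CH2 > H).

**Step 1**
Reactants: 1 2,5-dimethoxybenzoyl chloride; 2 2-(prop-2-yn-1-yloxy)oxane; 3 sodium iodide
Product: 6 2-(2,5-dimethoxyphenyl)-4-iodofuran, via ynone 4 (not isolated), via hydroxy iodoenone 5 (not isolated)
Conditions: PdCl2(PPh3)2 (2 mol%), CuI (4 mol%), NEt3 (1.0 equiv), THF, rt; then 3, TsOH·H2O, MeOH, rt
Reagents that add atoms: none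
Why: Zerovalent palladium, formed in the flask from PdCl2(PPh3)2, inserts into the C–Cl bond of 1, the copper acetylide made from 2, CuI and NEt3 transmetalates, and reductive elimination gives ynone 4; because only one equivalent of amine is present, the mixture can simply be acidified afterwards. TsOH with methanol removes the tetrahydropyranyl acetal and, with NaI, supplies HI: iodide adds in conjugate fashion to the ynone carbon β to the carbonyl (the future C4), and in the (E)-iodoenone 5 the free hydroxyl attacks the ketone carbon (the future C2) in a 5-exo-trig closure, after which the cyclic hemiketal loses water and the furan ring becomes aromatic. The closest known reaction type is the one-pot acyl Sonogashira coupling–hydrohalogenation–cyclocondensation of aroyl chlorides, protected propargyl alcohols and halide salts that gives 3-halofurans. No stereocentre is created. The selectivity needed is regiochemical, aryl at C2 and iodine at C4, and the substrate secures it: iodide can only add β to the carbonyl, the propargylic oxygen can only become O1, and although both iodoenone geometries form and interconvert under the acid, only the one with CH2OH cis to the aroyl group can close. The ortho-methoxy group must stay a spectator, which the room-temperature acid treatment should allow, since a competing 6-endo attack of that oxygen on the triple bond needs harsher activation.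

**Step 2**
Reactants: 7 4-methylpent-3-enoic acid
Product: 9 N-methoxy-N,4-dimethylpent-3-enamide, via acyl imidazolide 8 (not isolated)
Conditions: 1,1'-carbonyldiimidazole, CH2Cl2, 0 °C → rt; then MeNH(OMe)·HCl, rt
Reagents that add atoms: N,O-dimethylhydroxylamine hydrochloride, CNOC.Cl
Why: Weinreb amide formation through the acyl imidazolide is a standard amide coupling, and its nearly neutral conditions should leave the β,γ-double bond of 7 in place instead of moving it into conjugation.

**Step 3**
Reactants: 6 2-(2,5-dimethoxyphenyl)-4-iodofuran; 9 N-methoxy-N,4-dimethylpent-3-enamide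
Product: 12 1-[5-(2,5-dimethoxyphenyl)furan-3-yl]-4-methylpent-3-en-1-one, via furylmagnesium chloride 10 (not isolated), via tetrahedral magnesium adduct 11 (not isolated)
Conditions: iPrMgCl·LiCl (1.1 equiv), THF, −20 → 0 °C; then 9, −20 °C → rt; aq NH4Cl, 0 °C
Reagents that add atoms: none
Why: Iodine–magnesium exchange on the heteroaryl iodide followed by a Weinreb ketone synthesis should stop at the ketone, because the chelated adduct 11 does not collapse before the mildly acidic quench, so that neither a second addition nor base-induced migration of the skipped alkene can take place in the flask.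

**Step 4**
Reactants: 12 1-[5-(2,5-dimethoxyphenyl)furan-3-yl]-4-methylpent-3-en-1-one
Product: 14 (1S)-1-[5-(2,5-dimethoxyphenyl)furan-3-yl]-4-methylpent-3-en-1-ol, via catechol borate ester 13 (not isolated)
Conditions: (R)-2-methyl-CBS-oxazaborolidine [(3aR)-1-methyl-3,3-diphenyltetrahydro-1H,3H-pyrrolo[1,2-c][1,3,2]oxazaborole] (20 mol%), catecholborane (1.5 equiv), toluene, −78 °C; MeOH, then aq NaOH wash
Reagents that add atoms: none
Why: In this Corey–Bakshi–Shibata reduction the ketone binds to the ring boron of the (R)-oxazaborolidine with the flat furyl group as the large substituent and the CH2 chain as the small one, so that hydride from the nitrogen-bound catecholborane is delivered to the Re face and should set the (S)-carbinol, as this catalyst enantiomer does for acetophenone-type aryl alkyl ketones, while catecholborane at low temperature leaves the trisubstituted alkene untouched.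

**Step 5**
Reactants: 14 (1S)-1-[5-(2,5-dimethoxyphenyl)furan-3-yl]-4-methylpent-3-en-1-ol; 15 3-methylbut-2-enoyl chloride
Product: 16 (1S)-1-[5-(2,5-dimethoxyphenyl)furan-3-yl]-4-methylpent-3-en-1-yl 3-methylbut-2-enoate
Conditions: pyridine, 4-(dimethylamino)pyridine (cat.), CH2Cl2, 0 °C → rt
Reagents that add atoms: none
Why: Acylation of the secondary alcohol by the acid chloride under nucleophilic catalysis touches only the O–H bond, so the (S)-centre is retained, and pyridine is preferred to a trialkylamine in order to suppress vinylketene formation and the deconjugated 3-methylbut-3-enoate that would follow from it.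

**Step 6**
Reactants: 16 (1S)-1-[5-(2,5-dimethoxyphenyl)furan-3-yl]-4-methylpent-3-en-1-yl 3-methylbut-2-enoate
Product: 17 (1S)-1-[5-(3,6-dioxocyclohexa-1,4-dien-1-yl)furan-3-yl]-4-methylpent-3-en-1-yl 3-methylbut-2-enoate
Conditions: (NH4)2Ce(NO3)6 (2.5 equiv), MeCN–H2O, 0 °C, short contact time
Reagents that add atoms: water, O
Why: Oxidative demethylation of a hydroquinone dimethyl ether by tetravalent cerium removes two electrons from the dimethoxyarene, water attacks the two methoxy-bearing carbons and methanol is lost to give the quinone, and the brief treatment at 0 °C is meant to spare the furan, the two trisubstituted alkenes and the furylic ester whose C–O bond carries the stereocentre.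

**Compound list**
1 | 2,5-dimethoxybenzoyl chloride | COc1ccc(OC)c(C(=O)Cl)c1 | starting material
2 | 2-(prop-2-yn-1-yloxy)oxane (racemic) | C#CCOC1CCCCO1 | starting material
3 | sodium iodide | [Na+].[I-] | starting material
4 | 1-(2,5-dimethoxyphenyl)-4-(oxan-2-yloxy)but-2-yn-1-one | COc1ccc(OC)c(C(=O)C#CCOC2CCCCO2)c1 | intermediate
5 | (2E)-1-(2,5-dimethoxyphenyl)-4-hydroxy-3-iodobut-2-en-1-one | COc1ccc(OC)c(C(=O)/C=C(/I)CO)c1 | intermediate
6 | 2-(2,5-dimethoxyphenyl)-4-iodofuran | COc1ccc(OC)c(-c2cc(I)co2)c1 | intermediate
7 | 4-methylpent-3-enoic acid | CC(C)=CCC(=O)O | starting material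
8 | 1-(1H-imidazol-1-yl)-4-methylpent-3-en-1-one | CC(C)=CCC(=O)n1ccnc1 | intermediate
9 | N-methoxy-N,4-dimethylpent-3-enamide | CC(C)=CCC(=O)N(C)OC | intermediate
10 | [5-(2,5-dimethoxyphenyl)furan-3-yl]magnesium chloride | COc1ccc(OC)c(-c2cc([Mg]Cl)co2)c1 | intermediate
11 | chloromagnesium 1-[5-(2,5-dimethoxyphenyl)furan-3-yl]-1-[methoxy(methyl)amino]-4-methylpent-3-en-1-olate | COc1ccc(OC)c(-c2cc(C(CC=C(C)C)(O[Mg]Cl)N(C)OC)co2)c1 | intermediate
12 | 1-[5-(2,5-dimethoxyphenyl)furan-3-yl]-4-methylpent-3-en-1-one | CC(C)=CCC(=O)c1coc(-c2cc(OC)ccc2OC)c1 | intermediate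
13 | 2-{[(1S)-1-[5-(2,5-dimethoxyphenyl)furan-3-yl]-4-methylpent-3-en-1-yl]oxy}-1,3,2-benzodioxaborole | CC(C)=CC[C@H](OB1Oc2ccccc2O1)c1coc(-c2cc(OC)ccc2OC)c1 | intermediate
14 | (1S)-1-[5-(2,5-dimethoxyphenyl)furan-3-yl]-4-methylpent-3-en-1-ol | CC(C)=CC[C@H](O)c1coc(-c2cc(OC)ccc2OC)c1 | intermediate
15 | 3-methylbut-2-enoyl chloride | CC(C)=CC(=O)Cl | starting material
16 | (1S)-1-[5-(2,5-dimethoxyphenyl)furan-3-yl]-4-methylpent-3-en-1-yl 3-methylbut-2-enoate | CC(C)=CC[C@H](OC(=O)C=C(C)C)c1coc(-c2cc(OC)ccc2OC)c1 | intermediate
17 | (1S)-1-[5-(3,6-dioxocyclohexa-1,4-dien-1-yl)furan-3-yl]-4-methylpent-3-en-1-yl 3-methylbut-2-enoate | CC(C)=CC[C@H](OC(=O)C=C(C)C)c1coc(C2=CC(=O)C=CC2=O)c1 | target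

**Step count.** Total: 6 steps. Longest linear sequence: 5 steps (steps 1, 3, 4, 5 and 6; step 2 prepares the side-chain amide separately).

**Steps most likely to fail**

Step 1. The one-pot sequence may stall at the open-chain iodoenone or be diverted when the ortho-methoxy oxygen adds to the activated triple bond in a 6-endo mode with loss of its methyl group. The fallback makes the aryl–furan bond by cross-coupling instead of building the ring. It does not set out from 1, 2 or 3; the only numbered compound it draws on is Weinreb amide 9. Commercial 2,4-dibromofuran (Brc1coc(Br)c1) and (2,5-dimethoxyphenyl)boronic acid (COc1ccc(OC)c(B(O)O)c1) would be joined by Suzuki–Miyaura coupling (Pd(PPh3)4, K2CO3, dioxane–water, 80 °C). The coupling is expected at the more reactive C2–Br bond and should give 4-bromo-2-(2,5-dimethoxyphenyl)furan F1. Bromine–lithium exchange (n-BuLi, THF, −78 °C) would give [5-(2,5-dimethoxyphenyl)furan-3-yl]lithium F2, which is acylated with 9 at −78 °C and comes back to the route at ketone 12.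

Step 4. Discrimination between the two carbonyl faces may be poor, because the small 3-furyl ring and the unbranched CH2 chain differ less in size than the aryl and methyl groups of the model ketones. The fallback sets out from iodofuran 6 and comes back at carbinol 14 without passing through ketone 12; the stereocentre is then set by reagent-controlled allylboration of an aldehyde. Exchange as in step 3 gives 10, which is formylated with DMF to 5-(2,5-dimethoxyphenyl)furan-3-carbaldehyde F3. Brown allylation follows with (−)-B-allyldiisopinocampheylborane (from (−)-Ipc2BOMe and allylmagnesium bromide, Et2O, −78 °C; NaOH/H2O2 work-up). This reagent enantiomer converts benzaldehyde into the (S)-homoallylic alcohol and should give (1S)-1-[5-(2,5-dimethoxyphenyl)furan-3-yl]but-3-en-1-ol F4. Cross-metathesis with excess 2-methylbut-2-ene and second-generation Grubbs catalyst (CH2Cl2, 40 °C) converts the terminal alkene into the dimethyl-substituted alkene and rejoins the route at 14.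

Step 6. Over-oxidation is the concern: the radical cation is shared with the furan, so water may add at furan C5 and open the ring, and the strongly acidic medium may ionise the furylic C–O bond and erode the configuration. The fallback sets out from iodofuran 6 and comes back only at target 17. The methyl ethers are exchanged for silyl ethers before the side chain is built, so that the quinone is finally released by fluoride and a mild oxidant.
- BBr3 (CH2Cl2, −78 → 0 °C) would give 2-(4-iodofuran-2-yl)benzene-1,4-diol F5.
- TBSCl and imidazole (DMF) would give 2-[2,5-bis(tert-butyldimethylsilyloxy)phenyl]-4-iodofuran F6.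
- The operations of steps 3, 4 and 5 would then give in turn:
  - 1-{5-[2,5-bis(tert-butyldimethylsilyloxy)phenyl]furan-3-yl}-4-methylpent-3-en-1-one F7;
  - (1S)-1-{5-[2,5-bis(tert-butyldimethylsilyloxy)phenyl]furan-3-yl}-4-methylpent-3-en-1-ol F8;
  - (1S)-1-{5-[2,5-bis(tert-butyldimethylsilyloxy)phenyl]furan-3-yl}-4-methylpent-3-en-1-yl 3-methylbut-2-enoate F9.
- Bu4NF buffered with AcOH (THF, 0 °C) would release (1S)-1-[5-(2,5-dihydroxyphenyl)furan-3-yl]-4-methylpent-3-en-1-yl 3-methylbut-2-enoate F10.
- Ag2O (Et2O, rt) would oxidise this hydroquinone to 17.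

**Further compounds**
F1 | step 1 | 4-bromo-2-(2,5-dimethoxyphenyl)furan | COc1ccc(OC)c(-c2cc(Br)co2)c1
F2 | step 1 | [5-(2,5-dimethoxyphenyl)furan-3-yl]lithium | COc1ccc(OC)c(-c2cc([Li])co2)c1
F3 | step 4 | 5-(2,5-dimethoxyphenyl)furan-3-carbaldehyde | COc1ccc(OC)c(-c2cc(C=O)co2)c1
F4 | step 4 | (1S)-1-[5-(2,5-dimethoxyphenyl)furan-3-yl]but-3-en-1-ol | C=CC[C@H](O)c1coc(-c2cc(OC)ccc2OC)c1
F5 | step 6 | 2-(4-iodofuran-2-yl)benzene-1,4-diol | Oc1ccc(O)c(-c2cc(I)co2)c1
F6 | step 6 | 2-[2,5-bis(tert-butyldimethylsilyloxy)phenyl]-4-iodofuran | CC(C)(C)[Si](C)(C)Oc1ccc(O[Si](C)(C)C(C)(C)C)c(-c2cc(I)co2)c1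
F7 | step 6 | 1-{5-[2,5-bis(tert-butyldimethylsilyloxy)phenyl]furan-3-yl}-4-methylpent-3-en-1-one | CC(C)=CCC(=O)c1coc(-c2cc(O[Si](C)(C)C(C)(C)C)ccc2O[Si](C)(C)C(C)(C)C)c1
F8 | step 6 | (1S)-1-{5-[2,5-bis(tert-butyldimethylsilyloxy)phenyl]furan-3-yl}-4-methylpent-3-en-1-ol | CC(C)=CC[C@H](O)c1coc(-c2cc(O[Si](C)(C)C(C)(C)C)ccc2O[Si](C)(C)C(C)(C)C)c1
F9 | step 6 | (1S)-1-{5-[2,5-bis(tert-butyldimethylsilyloxy)phenyl]furan-3-yl}-4-methylpent-3-en-1-yl 3-methylbut-2-enoate | CC(C)=CC[C@H](OC(=O)C=C(C)C)c1coc(-c2cc(O[Si](C)(C)C(C)(C)C)ccc2O[Si](C)(C)C(C)(C)C)c1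
F10 | step 6 | (1S)-1-[5-(2,5-dihydroxyphenyl)furan-3-yl]-4-methylpent-3-en-1-yl 3-methylbut-2-enoate | CC(C)=CC[C@H](OC(=O)C=C(C)C)c1coc(-c2cc(O)ccc2O)c1
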